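**Strategy.** The cyclobutane is cut at C6–C7 of the carbocycle (bicyclo[4.2.0]oct-3-ene numbering: C1 and C6 ring fusion, peroxide on C2 and C5, pyranone on C7). The key step exploits quaternary C7: its carboxyl-derived carbon (later the pyranone) sits cis to C5, and its neighbour C6 is the end carbon of the C2–C5 diene that exists before photooxygenation. An Ireland–Claisen shift of a bridged eight-membered dienyl lactone therefore forms C6–C7, the four-membered ring and three stereocentres in one operation. The lactone is a 2-oxabicyclo[4.2.2]decadienone built on a Birch-derived cyclohexa-2,5-diene with one preset methyl stereocentre. The acid is afterwards grown into the methoxypyranone and photooxygenated.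

Key step: step 10

Remark (chemistry): C4 of lactone 16 is left as an epimer mixture because it becomes trigonal in step 10; the diene ring comes from a Birch reduction because a blocked 4,4-disubstituted cyclohexadienone lies uphill from its aryl allyl ether and is not a preparative product of a thermal aryl ether rearrangement.

Step 1
Reactants: 1 3,5-dimethylbenzoic acid
Product: 3 1,3,5-trimethylcyclohexa-2,5-diene-1-carboxylic acid, via dilithium enediolate 2 (not isolated)
Conditions: Li, NH3(l), THF, −78 °C; MeI, −78 °C to rt; aq. HCl work-up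
Reagents that add atoms: iodomethane, CI
Why: Birch reduction–alkylation, in which the carboxylate directs reduction to the 1,4-dihydro enediolate (protonated at the free para carbon) and MeI alkylates the carboxyl-bearing carbon, giving the non-stereogenic quaternary centre flanked by two skipped ring alkenes.

Step 2
Reactants: 3 1,3,5-trimethylcyclohexa-2,5-diene-1-carboxylic acid
Product: 5 1-(1,3,5-trimethylcyclohexa-2,5-dien-1-yl)ethan-1-one, via dilithium gem-diolate 4 (not isolated)
Conditions: MeLi (2.5 equiv), Et2O, 0 °C to rt; inverse quench into ice-water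
Reagents that add atoms: methyllithium, [Li]C
Why: Organolithium ketone synthesis from a carboxylic acid, in which the second MeLi adds to the lithium carboxylate and the stable gem-diolate collapses to the methyl ketone only on quench, so no tertiary alcohol should form.

Step 3
Reactants: 5 1-(1,3,5-trimethylcyclohexa-2,5-dien-1-yl)ethan-1-one; 6 triethyl phosphonoacetate
Product: 8 ethyl (2E)-3-(1,3,5-trimethylcyclohexa-2,5-dien-1-yl)but-2-enoate, via sodium phosphonate enolate 7 (not isolated)
Conditions: NaH, THF, 0 °C; then 5, 65 °C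
Reagents that add atoms: triethyl phosphonoacetate 6, CCOC(=O)CP(=O)(OCC)OCC
Why: Horner–Wadsworth–Emmons olefination of a tert-alkyl methyl ketone, in which the bulky ring carbon should end up trans to the ester and give the (E)-trisubstituted enoate.

Step 4
Reactants: 8 ethyl (2E)-3-(1,3,5-trimethylcyclohexa-2,5-dien-1-yl)but-2-enoate
Product: 9 ethyl (3S)-3-(1,3,5-trimethylcyclohexa-2,5-dien-1-yl)butanoate
Conditions: Cu(OAc)2·H2O (3 mol %), (S)-DTBM-SEGPHOS (3 mol %), (EtO)2MeSiH, t-BuOH, toluene, 0 °C to rt
Reagents that add atoms: none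
Why: Copper hydride asymmetric conjugate reduction (1,4-hydrosilylation) of a β,β-disubstituted enoate, in which the bisphosphine–CuH delivers hydride to one face of the β-carbon (methyl versus tert-alkyl) to set the (3S) centre while the ring alkenes are inert; the ligand hand is assigned by analogy with β-aryl crotonates and is to be confirmed on the product, the antipodal ligand being used if the sense is opposite.

Step 5
Reactants: 9 ethyl (3S)-3-(1,3,5-trimethylcyclohexa-2,5-dien-1-yl)butanoate
Product: 10 ethyl (3S)-3-(1,3,5-trimethyl-4-oxocyclohexa-2,5-dien-1-yl)butanoate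
Conditions: (C5H5NH)2Cr2O7, t-BuOOH, Celite, benzene, rt
Reagents that add atoms: tert-butyl hydroperoxide, CC(C)(C)OO
Why: Allylic oxidation at the doubly allylic ring CH2 (the weakest C–H bond), the standard conversion of 3,3-disubstituted cyclohexa-1,4-dienes into 4,4-disubstituted cyclohexa-2,5-dienones.

Step 6
Reactants: 10 ethyl (3S)-3-(1,3,5-trimethyl-4-oxocyclohexa-2,5-dien-1-yl)butanoate
Product: 11 ethyl (3S)-3-(cis-4-hydroxy-1,3,5-trimethylcyclohexa-2,5-dien-1-yl)butanoate (hydroxyl and butanoate arm on the same ring face)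
Conditions: NaBH4, CeCl3·7H2O, MeOH, −78 °C; aq. NaHCO3 work-up
Reagents that add atoms: none
Why: Luche 1,2-reduction, in which hydride should approach the carbonyl on the ring face opposite the branched arm on the quaternary carbon across the ring, leaving the hydroxyl cis to that arm; any trans epimer is removed on base-washed silica.

Step 7
Reactants: 11 ethyl (3S)-3-(cis-4-hydroxy-1,3,5-trimethylcyclohexa-2,5-dien-1-yl)butanoate
Product: 12 (3S)-3-(cis-4-hydroxy-1,3,5-trimethylcyclohexa-2,5-dien-1-yl)butanoic acid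
Conditions: LiOH, THF–H2O, rt; aq. NaH2PO4 to pH 5, 0 °C
Reagents that add atoms: lithium hydroxide (hydroxyl oxygen), [Li+].[OH-]
Why: Ester saponification under conditions the dienol tolerates, with the acid freed at pH 5 so that the doubly allylic alcohol is not ionised.

Step 8
Reactants: 12 (3S)-3-(cis-4-hydroxy-1,3,5-trimethylcyclohexa-2,5-dien-1-yl)butanoic acid
Product: 14 (5S)-5,6,8,9-tetramethyl-2-oxabicyclo[4.2.2]deca-7,9-dien-3-one, via mixed anhydride 13 (not isolated)
Conditions: 2-methyl-6-nitrobenzoic anhydride (MNBA), DMAP, Et3N, CH2Cl2, rt, slow addition at high dilution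
Reagents that add atoms: 2-methyl-6-nitrobenzoic anhydride (acyl group carried only by intermediate 13), Cc1cccc([N+](=O)[O-])c1C(=O)OC(=O)c1c(C)cccc1[N+](=O)[O-]
Why: Shiina lactonisation, in which the activated acyl group is attacked by the cis hydroxyl held across the shallow-boat cyclohexadiene within reach of the three-carbon arm, closing the bridged eight-membered lactone without acid.

Step 9
Reactants: 14 (5S)-5,6,8,9-tetramethyl-2-oxabicyclo[4.2.2]deca-7,9-dien-3-one
Product: 16 (4RS,5S)-4,5,6,8,9-pentamethyl-2-oxabicyclo[4.2.2]deca-7,9-dien-3-one, via lithium enolate 15 (not isolated)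
Conditions: LiN(iPr)2, THF, −78 °C; MeI, DMPU, −78 °C
Reagents that add atoms: iodomethane, CI
Why: Lactone enolate alkylation at low temperature; the new C4 centre needs no control because it becomes trigonal in step 10.

Step 10
Reactants: 16 (4RS,5S)-4,5,6,8,9-pentamethyl-2-oxabicyclo[4.2.2]deca-7,9-dien-3-one
Product: 20 (1R,6R,7S,8R)-1,3,5,7,8-pentamethylbicyclo[4.2.0]octa-2,4-diene-7-carboxylic acid, via lithium enolate 17 (not isolated), via silyl ketene acetal 18 (not isolated), via silyl ester 19 (not isolated)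
Conditions: LiN(iPr)2, THF, −78 °C; TBSCl, DMPU, −78 °C to rt, then 40 °C; AcOH–THF–H2O, rt
Reagents that add atoms: tert-butyldimethylsilyl chloride (silyl group carried only by intermediates 18 and 19), CC(C)(C)[Si](C)(C)Cl
Why: The base removes the C4 proton and TBSCl traps the enolate on oxygen as the ring-locked silyl ketene acetal 18, whose C4=C3–O2–C1–C9=C10 array undergoes a concerted suprafacial [3,3] Ireland–Claisen shift through a boat-like transition state, forming C4–C10 as the doubly allylic C1–O2 bond breaks. The closest known reaction type is the ring-contracting Ireland–Claisen rearrangement of medium-ring lactone silyl ketene acetals to cis-2-alkenylcycloalkanecarboxylic acids. The cyclobutane (old C4, C5, C6 and C10) is closed by contraction of the eight-membered lactone ring by four atoms, not by cyclisation of a free chain, so the ring fusion can only be cis. Product C7 (old C4) keeps its carboxyl on the concave face because that carbon stays tied through O2 to old C1 in the transition state, its methyl is therefore convex, and C1 and C6 follow from which ring alkene is attacked. The selectivity needed is the choice between the two diastereotopic ring alkenes: the (5R) methyl can point away from the diene ring only when the bridge leans over one of them (otherwise it sits on the π-face of the other alkene), and bonding to that alkene should give the (1R,6R,7S,8R) acid. The quaternary ring carbon blocks aromatisation, and the temperature is held below about 50 °C so that the bicyclo[4.2.0]octadiene does not open electrocyclically.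

Step 11
Reactants: 20 (1R,6R,7S,8R)-1,3,5,7,8-pentamethylbicyclo[4.2.0]octa-2,4-diene-7-carboxylic acid
Product: 21 [(1R,6R,7S,8R)-1,3,5,7,8-pentamethylbicyclo[4.2.0]octa-2,4-dien-7-yl]methanol
Conditions: LiAlH4, Et2O, 0 °C to 35 °C
Reagents that add atoms: none
Why: Hydride reduction of the carboxylic acid to the neopentyl primary alcohol, which leaves the diene and the four stereocentres untouched.

Step 12
Reactants: 21 [(1R,6R,7S,8R)-1,3,5,7,8-pentamethylbicyclo[4.2.0]octa-2,4-dien-7-yl]methanol
Product: 22 (1R,6R,7S,8R)-1,3,5,7,8-pentamethylbicyclo[4.2.0]octa-2,4-diene-7-carbaldehyde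
Conditions: Dess–Martin periodinane, NaHCO3, CH2Cl2, 0 °C to rt
Reagents that add atoms: none
Why: Buffered Dess–Martin oxidation to a non-enolisable aldehyde, mild enough for the acid-sensitive diene.

Step 13
Reactants: 22 (1R,6R,7S,8R)-1,3,5,7,8-pentamethylbicyclo[4.2.0]octa-2,4-diene-7-carbaldehyde; 23 methyl 2-methyl-3-oxopentanoate
Product: 25 methyl 5-hydroxy-2,4-dimethyl-3-oxo-5-[(1R,6R,7S,8R)-1,3,5,7,8-pentamethylbicyclo[4.2.0]octa-2,4-dien-7-yl]pentanoate (mixture at C2, C4 and C5), via dilithium dianion 24 (not isolated)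
Conditions: 23, LiN(iPr)2 (2.2 equiv), THF, −78 to 0 °C; then 22, −78 °C; aq. NH4Cl
Reagents that add atoms: methyl 2-methyl-3-oxopentanoate 23, CCC(=O)C(C)C(=O)OC
Why: Aldol addition of a β-keto ester dianion through its more reactive γ-carbon to the hindered aldehyde; the three new centres are erased in steps 14 and 15.

Step 14
Reactants: 25 methyl 5-hydroxy-2,4-dimethyl-3-oxo-5-[(1R,6R,7S,8R)-1,3,5,7,8-pentamethylbicyclo[4.2.0]octa-2,4-dien-7-yl]pentanoate
Product: 26 methyl 2,4-dimethyl-3,5-dioxo-5-[(1R,6R,7S,8R)-1,3,5,7,8-pentamethylbicyclo[4.2.0]octa-2,4-dien-7-yl]pentanoate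
Conditions: Dess–Martin periodinane, NaHCO3, CH2Cl2, 0 °C to rt
Reagents that add atoms: none
Why: Dess–Martin oxidation of the β-hydroxy ketone to the 3,5-diketo ester without retro-aldol cleavage.

Step 15
Reactants: 26 methyl 2,4-dimethyl-3,5-dioxo-5-[(1R,6R,7S,8R)-1,3,5,7,8-pentamethylbicyclo[4.2.0]octa-2,4-dien-7-yl]pentanoate
Product: 27 4-hydroxy-3,5-dimethyl-6-[(1R,6R,7S,8R)-1,3,5,7,8-pentamethylbicyclo[4.2.0]octa-2,4-dien-7-yl]-2H-pyran-2-one
Conditions: DBU, toluene, rt to 45 °C
Reagents that add atoms: none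
Why: Base-mediated cyclisation (lactonisation of the C5 enol oxygen onto the methyl ester) of a 3,5-diketo ester to the 4-hydroxy-2-pyranone.

Step 16
Reactants: 27 4-hydroxy-3,5-dimethyl-6-[(1R,6R,7S,8R)-1,3,5,7,8-pentamethylbicyclo[4.2.0]octa-2,4-dien-7-yl]-2H-pyran-2-one
Product: 28 2-methoxy-3,5-dimethyl-6-[(1R,6R,7S,8R)-1,3,5,7,8-pentamethylbicyclo[4.2.0]octa-2,4-dien-7-yl]-4H-pyran-4-one
Conditions: MeOTf, CH2Cl2, 0 °C to rt; aq. NaHCO3
Reagents that add atoms: methyl trifluoromethanesulfonate, COS(=O)(=O)C(F)(F)F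
Why: O-Methylation of the neutral hydroxypyranone at its ring carbonyl oxygen by a hard methylating agent, followed by proton loss, should give the 2-methoxy-4-pyranone form; the low temperature protects the diene.

Step 17
Reactants: 28 2-methoxy-3,5-dimethyl-6-[(1R,6R,7S,8R)-1,3,5,7,8-pentamethylbicyclo[4.2.0]octa-2,4-dien-7-yl]-4H-pyran-4-one
Product: 29 2-methoxy-3,5-dimethyl-6-[(1R,2R,5S,6R,7S,8R)-2,5-epidioxy-1,3,5,7,8-pentamethylbicyclo[4.2.0]oct-3-en-7-yl]-4H-pyran-4-one (CNP0183511.1)
Conditions: O2, methylene blue, visible light, CH2Cl2, 0 °C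
Reagents that add atoms: dioxygen, O=O
Why: [4+2] Cycloaddition of sensitised singlet oxygen to the cisoid C2–C5 diene from the convex face anti to the cyclobutane (the concave face is closed by the cyclobutane and its endo pyranone), which sets C2 and C5.

**Compound list**

1 | 3,5-dimethylbenzoic acid | Cc1cc(C)cc(C(=O)O)c1 | starting material
2 | dilithium enediolate of 3,5-dimethyl-1,4-dihydrobenzoic acid | [Li+].[Li+].[O-]C([O-])=C1C=C(C)CC(C)=C1 | intermediate (not isolated)
3 | 1,3,5-trimethylcyclohexa-2,5-diene-1-carboxylic acid | CC1=CC(C)(C(=O)O)C=C(C)C1 | intermediate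
4 | dilithium 1-(1,3,5-trimethylcyclohexa-2,5-dien-1-yl)ethane-1,1-diolate | [Li+].[Li+].CC([O-])([O-])C1(C)C=C(C)CC(C)=C1 | intermediate (not isolated)
5 | 1-(1,3,5-trimethylcyclohexa-2,5-dien-1-yl)ethan-1-one | CC(=O)C1(C)C=C(C)CC(C)=C1 | intermediate
6 | triethyl phosphonoacetate | CCOC(=O)CP(=O)(OCC)OCC | starting material
7 | sodium enolate of triethyl phosphonoacetate | [Na+].CCOC([O-])=CP(=O)(OCC)OCC | intermediate (not isolated)
8 | ethyl (2E)-3-(1,3,5-trimethylcyclohexa-2,5-dien-1-yl)but-2-enoate | CCOC(=O)/C=C(\C)C1(C)C=C(C)CC(C)=C1 | intermediate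
9 | ethyl (3S)-3-(1,3,5-trimethylcyclohexa-2,5-dien-1-yl)butanoate | CCOC(=O)C[C@H](C)C1(C)C=C(C)CC(C)=C1 | intermediate
10 | ethyl (3S)-3-(1,3,5-trimethyl-4-oxocyclohexa-2,5-dien-1-yl)butanoate | CCOC(=O)C[C@H](C)C1(C)C=C(C)C(=O)C(C)=C1 | intermediate
11 | ethyl (3S)-3-(cis-4-hydroxy-1,3,5-trimethylcyclohexa-2,5-dien-1-yl)butanoate (OH cis to the butanoate arm) | CCOC(=O)C[C@H](C)[C@]1(C)C=C(C)[C@H](O)C(C)=C1 | intermediate
12 | (3S)-3-(cis-4-hydroxy-1,3,5-trimethylcyclohexa-2,5-dien-1-yl)butanoic acid | OC(=O)C[C@H](C)[C@]1(C)C=C(C)[C@H](O)C(C)=C1 | intermediate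
13 | mixed anhydride of 12 with 2-methyl-6-nitrobenzoic acid | Cc1cccc([N+](=O)[O-])c1C(=O)OC(=O)C[C@H](C)[C@]1(C)C=C(C)[C@H](O)C(C)=C1 | intermediate (not isolated)
14 | (5S)-5,6,8,9-tetramethyl-2-oxabicyclo[4.2.2]deca-7,9-dien-3-one | O=C1C[C@H](C)C2(C)C=C(C)C(O1)C(C)=C2 | intermediate
15 | lithium enolate of 14 | [Li+].[O-]C1=C[C@H](C)C2(C)C=C(C)C(O1)C(C)=C2 | intermediate (not isolated)
16 | (4RS,5S)-4,5,6,8,9-pentamethyl-2-oxabicyclo[4.2.2]deca-7,9-dien-3-one (key-step precursor; C4 epimers) | CC1[C@H](C)C2(C)C=C(C)C(OC1=O)C(C)=C2 | intermediate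
17 | lithium enolate of 16 | [Li+].C[C@H]1C(C)=C([O-])OC2C(C)=CC1(C)C=C2C | intermediate (not isolated)
18 | (5R)-3-(tert-butyldimethylsilyloxy)-4,5,6,8,9-pentamethyl-2-oxabicyclo[4.2.2]deca-3,7,9-triene | C[C@H]1C(C)=C(O[Si](C)(C)C(C)(C)C)OC2C(C)=CC1(C)C=C2C | intermediate (not isolated)
19 | tert-butyldimethylsilyl (1R,6R,7S,8R)-1,3,5,7,8-pentamethylbicyclo[4.2.0]octa-2,4-diene-7-carboxylate | CC(C)(C)[Si](C)(C)OC(=O)[C@@]1(C)[C@H](C)[C@@]2(C)C=C(C)C=C(C)[C@@H]12 | intermediate (not isolated)
20 | (1R,6R,7S,8R)-1,3,5,7,8-pentamethylbicyclo[4.2.0]octa-2,4-diene-7-carboxylic acid (key-step product; cis ring fusion, three cyclobutane methyls convex, carboxyl concave) | O=C(O)[C@@]1(C)[C@H](C)[C@@]2(C)C=C(C)C=C(C)[C@@H]12 | intermediate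
21 | [(1R,6R,7S,8R)-1,3,5,7,8-pentamethylbicyclo[4.2.0]octa-2,4-dien-7-yl]methanol | OC[C@@]1(C)[C@H](C)[C@@]2(C)C=C(C)C=C(C)[C@@H]12 | intermediate
22 | (1R,6R,7S,8R)-1,3,5,7,8-pentamethylbicyclo[4.2.0]octa-2,4-diene-7-carbaldehyde | O=C[C@@]1(C)[C@H](C)[C@@]2(C)C=C(C)C=C(C)[C@@H]12 | intermediate
23 | methyl 2-methyl-3-oxopentanoate | CCC(=O)C(C)C(=O)OC | starting material
24 | dilithium dianion (bis-enolate) of 23 | [Li+].[Li+].COC([O-])=C(C)C([O-])=CC | intermediate (not isolated)
25 | methyl 5-hydroxy-2,4-dimethyl-3-oxo-5-[(1R,6R,7S,8R)-1,3,5,7,8-pentamethylbicyclo[4.2.0]octa-2,4-dien-7-yl]pentanoate (mixture at C2, C4, C5) | COC(=O)C(C)C(=O)C(C)C(O)[C@@]1(C)[C@H](C)[C@@]2(C)C=C(C)C=C(C)[C@@H]12 | intermediate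
26 | methyl 2,4-dimethyl-3,5-dioxo-5-[(1R,6R,7S,8R)-1,3,5,7,8-pentamethylbicyclo[4.2.0]octa-2,4-dien-7-yl]pentanoate | COC(=O)C(C)C(=O)C(C)C(=O)[C@@]1(C)[C@H](C)[C@@]2(C)C=C(C)C=C(C)[C@@H]12 | intermediate
27 | 4-hydroxy-3,5-dimethyl-6-[(1R,6R,7S,8R)-1,3,5,7,8-pentamethylbicyclo[4.2.0]octa-2,4-dien-7-yl]-2H-pyran-2-one | Cc1c(O)c(C)c(oc1=O)[C@@]1(C)[C@H](C)[C@@]2(C)C=C(C)C=C(C)[C@@H]12 | intermediate
28 | 2-methoxy-3,5-dimethyl-6-[(1R,6R,7S,8R)-1,3,5,7,8-pentamethylbicyclo[4.2.0]octa-2,4-dien-7-yl]-4H-pyran-4-one | COc1oc(c(C)c(=O)c1C)[C@@]1(C)[C@H](C)[C@@]2(C)C=C(C)C=C(C)[C@@H]12 | intermediate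
29 | 2-methoxy-3,5-dimethyl-6-[(1R,2R,5S,6R,7S,8R)-2,5-epidioxy-1,3,5,7,8-pentamethylbicyclo[4.2.0]oct-3-en-7-yl]-4H-pyran-4-one (peroxide anti to the cyclobutane) | COc1oc([C@@]2(C)[C@H](C)[C@@]3(C)[C@@H]4OO[C@@](C)(C=C4C)[C@@H]23)c(C)c(=O)c1C | target

**Totals.** Total step count: 17. Longest linear sequence: 17 steps (1 to 29); 6 and 23 are purchased and enter directly.

**Steps most likely to fail**

Step 10 (ring contraction). The tertiary, bridge-shielded C4 proton may be removed slowly or incompletely. The methyl-bearing ketene acetal may need more heat than the product diene tolerates before it opens electrocyclically. It may also bond to the wrong ring alkene, because the C4 methyl crowds the convex position beside the C5 methyl. The fallback sets out from 14 and returns at 20, and builds the quaternary centre after the contraction instead of during it. Lactone 14 is deprotonated to 15 as in step 9 but trapped with TBSCl (THF–DMPU, −78 °C) to give the α-unsubstituted silyl ketene acetal F1, the closest match to the known medium-ring contractions. On warming this should rearrange to silyl ester F2, and AcOH–THF–H2O frees the des-7-methyl acid F3 (carboxyl concave, C7–H convex). LiN(iPr)2 (2.2 equiv, THF–DMPU, −78 to 0 °C) converts F3 into dilithium enediolate F4. MeI should alkylate its exocyclic enolate carbon from the open convex face (carboxylic acid dianion alkylation), placing the methyl convex and the carboxyl concave as in 20.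

Step 8 (lactonisation). Intermolecular esterification may outrun closure of the bridged eight-membered ring, or the doubly allylic alcohol may ionise and rearrange to an arene as acidic by-products build up. The fallback sets out from 11 and returns at 14, and transfers the acyl group at the aldehyde oxidation level under base. Ester 11 is reduced with iBu2AlH (2.2 equiv, CH2Cl2, −78 °C) to (3S)-3-(cis-4-hydroxy-1,3,5-trimethylcyclohexa-2,5-dien-1-yl)butanal F5. Carbene-catalysed oxidative lactonisation (1,3-dimesitylimidazolium chloride, DBU, 3,3',5,5'-tetra-tert-butyldiphenoquinone, THF, rt, slow addition) then generates an acyl azolium that the cis hydroxyl should capture intramolecularly to give 14.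

Step 6 (dienone reduction). Facial discrimination by the remote quaternary carbon may be poor, so that much of the material becomes the trans carbinol, which cannot bridge. The fallback sets out from 10 and returns at 11, and fixes the carbinol configuration by SN2 inversion instead of by hydride bias. The trans-dienol ester F6 from the same reduction is subjected to a Mitsunobu reaction with 4-nitrobenzoic acid (PPh3, DIAD, toluene, 0 °C), which should give the cis 4-nitrobenzoate F7 with inversion. K2CO3 in EtOH then removes the nitrobenzoate to give 11.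

Further compounds
F1 | step 10 | (5S)-3-(tert-butyldimethylsilyloxy)-5,6,8,9-tetramethyl-2-oxabicyclo[4.2.2]deca-3,7,9-triene | C[C@H]1C=C(O[Si](C)(C)C(C)(C)C)OC2C(C)=CC1(C)C=C2C
F2 | step 10 | tert-butyldimethylsilyl ester of F3 | CC(C)(C)[Si](C)(C)OC(=O)[C@H]1[C@H](C)[C@@]2(C)C=C(C)C=C(C)[C@@H]12
F3 | step 10 | 1,3,5,8-tetramethylbicyclo[4.2.0]octa-2,4-diene-7-carboxylic acid (cis-fused, carboxyl concave, 8-methyl convex) | O=C(O)[C@H]1[C@H](C)[C@@]2(C)C=C(C)C=C(C)[C@@H]12
F4 | step 10 | dilithium enediolate of F3 | [Li+].[Li+].[O-]C([O-])=C1[C@H](C)[C@@]2(C)C=C(C)C=C(C)[C@@H]12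
F5 | step 8 | (3S)-3-(cis-4-hydroxy-1,3,5-trimethylcyclohexa-2,5-dien-1-yl)butanal | O=CC[C@H](C)[C@]1(C)C=C(C)[C@H](O)C(C)=C1
F6 | step 6 | ethyl (3S)-3-(trans-4-hydroxy-1,3,5-trimethylcyclohexa-2,5-dien-1-yl)butanoate | CCOC(=O)C[C@H](C)[C@]1(C)C=C(C)[C@@H](O)C(C)=C1
F7 | step 6 | ethyl (3S)-3-[cis-4-(4-nitrobenzoyloxy)-1,3,5-trimethylcyclohexa-2,5-dien-1-yl]butanoate | CCOC(=O)C[C@H](C)[C@]1(C)C=C(C)[C@H](OC(=O)c2ccc(cc2)[N+](=O)[O-])C(C)=C1
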